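**Plan**

- The target is a linear hexamer of oxygenated benzene rings, lettered A (2,4,6-trihydroxyphenyl end) to F (3,4,5-trihydroxyphenyl end), joined by five diaryl ether bonds; it has no stereocentre and no stereogenic double bond, so no stereocontrol is needed.
- Retrosynthesis removes fifteen O-methyl groups, then cuts the ether bonds E–O–F, D–O–E, C–O–D and B–O–C, each between the oxygen on the doubly ortho-oxygenated carbon (kept as a phenol) and the less hindered carbon of the outer ring (an aryl halide).
- The A–O–B ether is kept and ring A is opened at its C5–C6 bond instead. Ring A is a phloroglucinol (OH on C1, C3, C5) whose C2, the carbon between two hydroxyls, carries the ring B oxygen, which is the pattern of a 3,5-dioxo ester chain with the aryloxy group on the carbon between the two ketones.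
- Forward: the ring B phenol (from syringaldehyde) is O-alkylated with 3-chloropentane-2,4-dione, each of the two methyl groups is carboxylated with one molecule of dimethyl carbonate, and a Dieckmann condensation closes ring A; the ester is then removed, ring A is methylated and the ring B phenol is unmasked.
- Rings C, D, E and F are added one at a time by Ullmann coupling of the growing hindered phenol with an aryl halide; for C, D and E the halide is a bromobenzaldehyde whose formyl group becomes the next phenol by Baeyer–Villiger oxidation, and BBr3 finally frees all hydroxyls.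

Key step: step 5

Remark on the chemistry: compounds 8, 10 and 21 (and fallback compound F6) are transient and stereochemically undefined (racemic or epimerising), so their SMILES carry no stereo descriptors; nothing in the target depends on them.

**Route**

Step 1
Reactants: 1 syringaldehyde (4-hydroxy-3,5-dimethoxybenzaldehyde)
Product: 2 4-(benzyloxy)-3,5-dimethoxybenzaldehyde
Conditions: BnBr, K2CO3, DMF, 60 °C
Reagents that add atoms: benzyl bromide, BrCc1ccccc1
Why: Williamson etherification of the acidic, para-formyl-activated phenol with a reactive benzylic bromide, under which the non-enolisable aldehyde is inert.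

Step 2
Reactants: 2 4-(benzyloxy)-3,5-dimethoxybenzaldehyde
Product: 4 4-(benzyloxy)-3,5-dimethoxyphenol, via aryl formate 3 (not isolated)
Conditions: mCPBA (1.2 equiv), CH2Cl2, 0 °C to rt; aqueous wash; then Et3N (cat.), MeOH, rt
Reagents that add atoms: 3-chloroperoxybenzoic acid (mCPBA), OOC(=O)c1cccc(Cl)c1
Why: Baeyer–Villiger (Dakin-type) oxidation in which the electron-rich trialkoxyaryl group migrates in preference to hydrogen, followed by base-catalysed methanolysis of the labile aryl formate.

Step 3
Reactants: 4 4-(benzyloxy)-3,5-dimethoxyphenol; 5 3-chloropentane-2,4-dione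
Product: 6 3-[4-(benzyloxy)-3,5-dimethoxyphenoxy]pentane-2,4-dione
Conditions: Cs2CO3 (1.2 equiv), acetone, 56 °C
Reagents that add atoms: none
Why: Williamson-type SN2 O-alkylation of the unhindered phenoxide by a chloride activated by two flanking carbonyl groups, the usual entry to 3-aryloxypentane-2,4-diones.

Step 4
Reactants: 6 3-[4-(benzyloxy)-3,5-dimethoxyphenoxy]pentane-2,4-dione; 7 dimethyl carbonate
Product: 9 dimethyl 4-[4-(benzyloxy)-3,5-dimethoxyphenoxy]-3,5-dioxoheptanedioate, via monoester 8 (not isolated)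
Conditions: LiN(i-Pr)2 (3.3 equiv), THF, −78 to 0 °C; (MeO)2CO (1.1 equiv), −78 °C; LiN(i-Pr)2 (2.2 equiv), −78 to −20 °C; (MeO)2CO (1.5 equiv), −78 °C; AcOH quench
Reagents that add atoms: dimethyl carbonate (second molar equivalent, the same compound as 7, which supplies the second methoxycarbonyl group), COC(=O)OC
Why: Claisen-type C-carboxylation of β-dicarbonyl polyanions, each of the two charges of dimethyl carbonate delivering one CO2Me group with loss of methoxide: the 1,3-dianion of the diketone reacts at its terminal carbon with the first molecule, keto ester 8 is held as an unreactive enolate at C2 and C4, and fresh base ionises the remaining methyl group so that the second terminus is carboxylated by the second molecule in the same way while the central carbon, the least nucleophilic site of each polyanion, is untouched.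

Step 5
Reactants: 9 dimethyl 4-[4-(benzyloxy)-3,5-dimethoxyphenoxy]-3,5-dioxoheptanedioate
Product: 11 methyl 3-[4-(benzyloxy)-3,5-dimethoxyphenoxy]-2,4,6-trihydroxybenzoate, via cyclohexanetrione ester 10 (not isolated)
Conditions: Mg(OMe)2 (3 equiv), MeOH, 65 °C; then 1 M HCl, 0 °C
Reagents that add atoms: none
Why: Mg(OMe)2 turns 9 into a magnesium-chelated polyenolate in which C6, the methylene flanked by the C5 ketone and the C7 ester, attacks the C1 ester carbonyl; loss of methoxide gives trione 10, which tautomerises to the aromatic phloroglucinol and is held as its phenoxide, so the closure is driven to completion. The reaction is an intramolecular Claisen (Dieckmann) condensation, the known base-mediated cyclisation of 3,5-dioxo diesters and related triketo esters to phloroglucinol carboxylates that mimics polyketide aromatisation. Ring A closes in a 6-exo-trig mode (6-enolexo with respect to the ester enolate), the former C1 to C6 of the chain becoming the six ring carbons and C7 remaining as the ester. No stereocentre is created, since the sp3 carbons of 10 disappear on enolisation. The step needs C-acylation at C6 to win over O-acylation to a 4-hydroxy-2-pyranone and over retro-Claisen cleavage next to the aryloxy-bearing C4; the symmetry of 9 makes the two possible closures (C6 onto C1, C2 onto C7) the same reaction, no other carbanion can reach an ester through a five- or six-membered transition state, magnesium chelation of the β-dicarbonyl units favours attack through carbon and shields the ketones from methoxide, and a pyranone, if formed, is reopened by methoxide whereas aromatisation is irreversible. The ether carbon that would be flanked by two oxygens in an aryl–aryl ether coupling is here the sp3 carbon C4 between two ketones, already bonded to the ring B oxygen by the SN2 alkylation of step 3.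

Step 6
Reactants: 11 methyl 3-[4-(benzyloxy)-3,5-dimethoxyphenoxy]-2,4,6-trihydroxybenzoate
Product: 13 2-[4-(benzyloxy)-3,5-dimethoxyphenoxy]benzene-1,3,5-triol, via trihydroxybenzoic acid 12 (not isolated)
Conditions: KOH, degassed H2O/MeOH, 80 °C, argon; then HCl to pH 2, 60 °C
Reagents that add atoms: none
Why: Saponification of the phloroglucinol carboxylate followed by protodecarboxylation of the 2,4,6-trihydroxybenzoic acid, which loses CO2 readily through ipso protonation of its keto tautomer, while benzyl, methyl and diaryl ethers are stable to both media.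

Step 7
Reactants: 13 2-[4-(benzyloxy)-3,5-dimethoxyphenoxy]benzene-1,3,5-triol
Product: 14 2-(benzyloxy)-1,3-dimethoxy-5-(2,4,6-trimethoxyphenoxy)benzene
Conditions: Me2SO4 (4 equiv), K2CO3, acetone, 56 °C
Reagents that add atoms: dimethyl sulfate, COS(=O)(=O)OC
Why: Exhaustive Williamson O-methylation with a hard methylating agent and carbonate base, conditions under which phloroglucinols give aryl methyl ethers rather than C-methylated products.

Step 8
Reactants: 14 2-(benzyloxy)-1,3-dimethoxy-5-(2,4,6-trimethoxyphenoxy)benzene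
Product: 15 AB phenol (2,6-dimethoxy-4-(2,4,6-trimethoxyphenoxy)phenol)
Conditions: H2 (1 atm), Pd/C, EtOAc/MeOH, rt
Reagents that add atoms: none
Why: Catalytic hydrogenolysis cleaves only the benzylic C–O bond and leaves aryl methyl ethers and the diaryl ether intact, unmasking the single ring B phenol.

Step 9
Reactants: 15 AB phenol; 16 4-bromo-2,6-dimethoxybenzaldehyde
Product: 17 ABC aldehyde (4-[2,6-dimethoxy-4-(2,4,6-trimethoxyphenoxy)phenoxy]-2,6-dimethoxybenzaldehyde)
Conditions: CuI (10 mol %), picolinic acid (20 mol %), K3PO4 (2 equiv), DMSO, 90 °C, argon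
Reagents that add atoms: none
Why: Ullmann-type copper-catalysed C–O coupling with a picolinate ligand, which accepts 2,6-disubstituted phenols, here with a bromide that is unhindered and activated by the para-formyl group.

Step 10
Reactants: 17 ABC aldehyde
Product: 19 ABC phenol (4-[2,6-dimethoxy-4-(2,4,6-trimethoxyphenoxy)phenoxy]-2,6-dimethoxyphenol), via ABC formate 18 (not isolated)
Conditions: mCPBA (1.1 equiv), CH2Cl2, 0 °C; aqueous wash; then Et3N (cat.), MeOH, rt
Reagents that add atoms: 3-chloroperoxybenzoic acid (mCPBA), OOC(=O)c1cccc(Cl)c1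
Why: Baeyer–Villiger oxidation of a 2,6-dimethoxy-4-aryloxybenzaldehyde, whose very electron-rich aryl group migrates fast at 0 °C so that one equivalent of peracid is consumed by the aldehyde before the methoxylated rings can be attacked, followed by methanolysis of the formate.

Step 11
Reactants: 20 5-bromo-1,2,3-trimethoxybenzene
Product: 22 6-bromo-2,3,4-trimethoxybenzaldehyde, via chloro(methoxy)methyl arene 21 (not isolated)
Conditions: Cl2CHOMe, TiCl4, CH2Cl2, −10 to 0 °C; then H2O
Reagents that add atoms: dichloromethyl methyl ether, COC(Cl)Cl; water, O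
Why: Rieche formylation (Friedel–Crafts type), regiochemically unambiguous because the only two free positions are equivalent and each lies ortho and para to methoxy groups.

Step 12
Reactants: 19 ABC phenol; 22 6-bromo-2,3,4-trimethoxybenzaldehyde
Product: 23 ABCD aldehyde (6-{4-[2,6-dimethoxy-4-(2,4,6-trimethoxyphenoxy)phenoxy]-2,6-dimethoxyphenoxy}-2,3,4-trimethoxybenzaldehyde)
Conditions: CuI (10 mol %), picolinic acid (20 mol %), K3PO4 (2 equiv), DMSO, 100 °C, argon
Reagents that add atoms: none
Why: Ullmann-type C–O coupling in which the ortho-formyl group activates the bromide and assists copper (ortho effect), the bromide having only this one ortho substituent.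

Step 13
Reactants: 23 ABCD aldehyde
Product: 25 ABCD phenol (6-{4-[2,6-dimethoxy-4-(2,4,6-trimethoxyphenoxy)phenoxy]-2,6-dimethoxyphenoxy}-2,3,4-trimethoxyphenol), via ABCD formate 24 (not isolated)
Conditions: mCPBA (1.1 equiv), CH2Cl2, 0 °C; aqueous wash; then Et3N (cat.), MeOH, rt
Reagents that add atoms: 3-chloroperoxybenzoic acid (mCPBA), OOC(=O)c1cccc(Cl)c1
Why: Baeyer–Villiger oxidation of an aldehyde flanked by aryloxy and methoxy groups and para to a further methoxy group, so aryl migration is strongly favoured, followed by formate methanolysis.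

Step 14
Reactants: 25 ABCD phenol; 16 4-bromo-2,6-dimethoxybenzaldehyde
Product: 26 ABCDE aldehyde (4-(6-{4-[2,6-dimethoxy-4-(2,4,6-trimethoxyphenoxy)phenoxy]-2,6-dimethoxyphenoxy}-2,3,4-trimethoxyphenoxy)-2,6-dimethoxybenzaldehyde)
Conditions: CuI (10 mol %), picolinic acid (20 mol %), K3PO4 (2 equiv), DMSO, 100 °C, argon
Reagents that add atoms: none
Why: Ullmann-type C–O coupling of the doubly ortho-substituted ring D phenol with the same unhindered, para-formyl-activated bromide used for ring C.

Step 15
Reactants: 26 ABCDE aldehyde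
Product: 28 ABCDE phenol (4-(6-{4-[2,6-dimethoxy-4-(2,4,6-trimethoxyphenoxy)phenoxy]-2,6-dimethoxyphenoxy}-2,3,4-trimethoxyphenoxy)-2,6-dimethoxyphenol), via ABCDE formate 27 (not isolated)
Conditions: mCPBA (1.1 equiv), CH2Cl2, 0 °C; aqueous wash; then Et3N (cat.), MeOH, rt
Reagents that add atoms: 3-chloroperoxybenzoic acid (mCPBA), OOC(=O)c1cccc(Cl)c1
Why: Baeyer–Villiger oxidation of the 2,6-dimethoxy-4-aryloxybenzaldehyde as in step 10, followed by formate methanolysis.

Step 16
Reactants: 28 ABCDE phenol; 29 5-iodo-1,2,3-trimethoxybenzene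
Product: 30 pentadeca-O-methyl ether of the target (rings A to F with all fifteen hydroxyls as OMe)
Conditions: CuI (10 mol %), picolinic acid (20 mol %), K3PO4 (2 equiv), DMSO, 90 °C, argon
Reagents that add atoms: none
Why: Ullmann-type C–O coupling of a 2,6-dimethoxyphenol with an unhindered aryl iodide, the classical way to assemble permethylated phlorethol-type ethers.

Step 17
Reactants: 30 pentadeca-O-methyl ether of the target
Product: 31 CNP0175585.0 (2-{4-[4-(2-{3,5-dihydroxy-4-(3,4,5-trihydroxyphenoxy)phenoxy}-3,4,5-trihydroxyphenoxy)-3,5-dihydroxyphenoxy]-3,5-dihydroxyphenoxy}benzene-1,3,5-triol)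
Conditions: BBr3 (about 30 equiv), CH2Cl2, −78 °C to rt; then H2O, 0 °C, argon
Reagents that add atoms: none
Why: Lewis-acid demethylation of aryl methyl ethers by bromide attack on the O-methyl carbon of the boron-complexed ether, a reaction that leaves diaryl ether bonds untouched.

**Compound list**

1 | syringaldehyde (4-hydroxy-3,5-dimethoxybenzaldehyde) | COc1cc(C=O)cc(OC)c1O | starting material
2 | 4-(benzyloxy)-3,5-dimethoxybenzaldehyde | COc1cc(C=O)cc(OC)c1OCc1ccccc1 | intermediate
3 | 4-(benzyloxy)-3,5-dimethoxyphenyl formate | COc1cc(OC=O)cc(OC)c1OCc1ccccc1 | intermediate (not isolated)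
4 | 4-(benzyloxy)-3,5-dimethoxyphenol (ring B unit) | COc1cc(O)cc(OC)c1OCc1ccccc1 | intermediate
5 | 3-chloropentane-2,4-dione | CC(=O)C(Cl)C(C)=O | starting material
6 | 3-[4-(benzyloxy)-3,5-dimethoxyphenoxy]pentane-2,4-dione | CC(=O)C(Oc1cc(OC)c(OCc2ccccc2)c(OC)c1)C(C)=O | intermediate
7 | dimethyl carbonate | COC(=O)OC | starting material
8 | methyl 4-[4-(benzyloxy)-3,5-dimethoxyphenoxy]-3,5-dioxohexanoate (racemic, enolisable) | COC(=O)CC(=O)C(Oc1cc(OC)c(OCc2ccccc2)c(OC)c1)C(C)=O | intermediate (not isolated)
9 | dimethyl 4-[4-(benzyloxy)-3,5-dimethoxyphenoxy]-3,5-dioxoheptanedioate | COC(=O)CC(=O)C(Oc1cc(OC)c(OCc2ccccc2)c(OC)c1)C(=O)CC(=O)OC | intermediate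
10 | methyl 3-[4-(benzyloxy)-3,5-dimethoxyphenoxy]-2,4,6-trioxocyclohexane-1-carboxylate (keto tautomer of 11, sp3 centres epimerising) | COC(=O)C1C(=O)CC(=O)C(Oc2cc(OC)c(OCc3ccccc3)c(OC)c2)C1=O | intermediate (not isolated)
11 | methyl 3-[4-(benzyloxy)-3,5-dimethoxyphenoxy]-2,4,6-trihydroxybenzoate (AB dimer ester) | COC(=O)c1c(O)cc(O)c(Oc2cc(OC)c(OCc3ccccc3)c(OC)c2)c1O | intermediate
12 | 3-[4-(benzyloxy)-3,5-dimethoxyphenoxy]-2,4,6-trihydroxybenzoic acid | OC(=O)c1c(O)cc(O)c(Oc2cc(OC)c(OCc3ccccc3)c(OC)c2)c1O | intermediate (not isolated)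
13 | 2-[4-(benzyloxy)-3,5-dimethoxyphenoxy]benzene-1,3,5-triol | Oc1cc(O)c(Oc2cc(OC)c(OCc3ccccc3)c(OC)c2)c(O)c1 | intermediate
14 | 2-(benzyloxy)-1,3-dimethoxy-5-(2,4,6-trimethoxyphenoxy)benzene | COc1cc(OC)c(Oc2cc(OC)c(OCc3ccccc3)c(OC)c2)c(OC)c1 | intermediate
15 | AB phenol, 2,6-dimethoxy-4-(2,4,6-trimethoxyphenoxy)phenol | COc1cc(OC)c(Oc2cc(OC)c(O)c(OC)c2)c(OC)c1 | intermediate
16 | 4-bromo-2,6-dimethoxybenzaldehyde (ring C and ring E unit) | COc1cc(Br)cc(OC)c1C=O | starting material
17 | ABC aldehyde, 4-[2,6-dimethoxy-4-(2,4,6-trimethoxyphenoxy)phenoxy]-2,6-dimethoxybenzaldehyde | COc1cc(OC)c(Oc2cc(OC)c(Oc3cc(OC)c(C=O)c(OC)c3)c(OC)c2)c(OC)c1 | intermediate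
18 | ABC formate, 4-[2,6-dimethoxy-4-(2,4,6-trimethoxyphenoxy)phenoxy]-2,6-dimethoxyphenyl formate | COc1cc(OC)c(Oc2cc(OC)c(Oc3cc(OC)c(OC=O)c(OC)c3)c(OC)c2)c(OC)c1 | intermediate (not isolated)
19 | ABC phenol, 4-[2,6-dimethoxy-4-(2,4,6-trimethoxyphenoxy)phenoxy]-2,6-dimethoxyphenol | COc1cc(OC)c(Oc2cc(OC)c(Oc3cc(OC)c(O)c(OC)c3)c(OC)c2)c(OC)c1 | intermediate
20 | 5-bromo-1,2,3-trimethoxybenzene | COc1cc(Br)cc(OC)c1OC | starting material
21 | 1-bromo-2-[chloro(methoxy)methyl]-3,4,5-trimethoxybenzene (racemic) | COC(Cl)c1c(Br)cc(OC)c(OC)c1OC | intermediate (not isolated)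
22 | 6-bromo-2,3,4-trimethoxybenzaldehyde (ring D unit) | COc1cc(Br)c(C=O)c(OC)c1OC | intermediate
23 | ABCD aldehyde, 6-{4-[2,6-dimethoxy-4-(2,4,6-trimethoxyphenoxy)phenoxy]-2,6-dimethoxyphenoxy}-2,3,4-trimethoxybenzaldehyde | COc1cc(OC)c(Oc2cc(OC)c(Oc3cc(OC)c(Oc4cc(OC)c(OC)c(OC)c4C=O)c(OC)c3)c(OC)c2)c(OC)c1 | intermediate
24 | ABCD formate, the aryl formate corresponding to 23 (OCHO in place of CHO) | COc1cc(OC)c(Oc2cc(OC)c(Oc3cc(OC)c(Oc4cc(OC)c(OC)c(OC)c4OC=O)c(OC)c3)c(OC)c2)c(OC)c1 | intermediate (not isolated)
25 | ABCD phenol, 6-{4-[2,6-dimethoxy-4-(2,4,6-trimethoxyphenoxy)phenoxy]-2,6-dimethoxyphenoxy}-2,3,4-trimethoxyphenol | COc1cc(OC)c(Oc2cc(OC)c(Oc3cc(OC)c(Oc4cc(OC)c(OC)c(OC)c4O)c(OC)c3)c(OC)c2)c(OC)c1 | intermediate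
26 | ABCDE aldehyde, 4-(6-{4-[2,6-dimethoxy-4-(2,4,6-trimethoxyphenoxy)phenoxy]-2,6-dimethoxyphenoxy}-2,3,4-trimethoxyphenoxy)-2,6-dimethoxybenzaldehyde | COc1cc(OC)c(Oc2cc(OC)c(Oc3cc(OC)c(Oc4cc(OC)c(OC)c(OC)c4Oc4cc(OC)c(C=O)c(OC)c4)c(OC)c3)c(OC)c2)c(OC)c1 | intermediate
27 | ABCDE formate, the aryl formate corresponding to 26 (OCHO in place of CHO) | COc1cc(OC)c(Oc2cc(OC)c(Oc3cc(OC)c(Oc4cc(OC)c(OC)c(OC)c4Oc4cc(OC)c(OC=O)c(OC)c4)c(OC)c3)c(OC)c2)c(OC)c1 | intermediate (not isolated)
28 | ABCDE phenol, 4-(6-{4-[2,6-dimethoxy-4-(2,4,6-trimethoxyphenoxy)phenoxy]-2,6-dimethoxyphenoxy}-2,3,4-trimethoxyphenoxy)-2,6-dimethoxyphenol | COc1cc(OC)c(Oc2cc(OC)c(Oc3cc(OC)c(Oc4cc(OC)c(OC)c(OC)c4Oc4cc(OC)c(O)c(OC)c4)c(OC)c3)c(OC)c2)c(OC)c1 | intermediate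
29 | 5-iodo-1,2,3-trimethoxybenzene (ring F unit) | COc1cc(I)cc(OC)c1OC | starting material
30 | pentadeca-O-methyl ether of the target, 2-{4-[4-(2-{3,5-dimethoxy-4-(3,4,5-trimethoxyphenoxy)phenoxy}-3,4,5-trimethoxyphenoxy)-3,5-dimethoxyphenoxy]-3,5-dimethoxyphenoxy}-1,3,5-trimethoxybenzene | COc1cc(OC)c(Oc2cc(OC)c(Oc3cc(OC)c(Oc4cc(OC)c(OC)c(OC)c4Oc4cc(OC)c(Oc5cc(OC)c(OC)c(OC)c5)c(OC)c4)c(OC)c3)c(OC)c2)c(OC)c1 | intermediate
31 | CNP0175585.0, 2-{4-[4-(2-{3,5-dihydroxy-4-(3,4,5-trihydroxyphenoxy)phenoxy}-3,4,5-trihydroxyphenoxy)-3,5-dihydroxyphenoxy]-3,5-dihydroxyphenoxy}benzene-1,3,5-triol | Oc1cc(O)c(Oc2cc(O)c(Oc3cc(O)c(Oc4cc(O)c(O)c(O)c4Oc4cc(O)c(Oc5cc(O)c(O)c(O)c5)c(O)c4)c(O)c3)c(O)c2)c(O)c1 | target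

**Step count and risks**

Total step count: 17. Longest linear sequence: 16 steps (steps 1 to 10 and 12 to 17, from syringaldehyde 1); step 11 is a one-step side branch.

Steps most likely to fail:

Step 4 (double carboxylation). The keto ester enolate formed after the first carboxylation may resist further ionisation, or proton transfer from it may quench the remaining terminal carbanion, so that the sequence stalls at the monoester or carboxylation goes to oxygen. The fallback installs the two ester arms without a polyanion of the chain; it sets out from phenol 4 and returns at diester 9. Phenol 4 would be alkylated with methyl 4-chloro-3-oxobutanoate (NaH, 2 equiv, THF) to methyl 4-[4-(benzyloxy)-3,5-dimethoxyphenoxy]-3-oxobutanoate F1. Silylation (Me3SiCl, Et3N) would give methyl 4-[4-(benzyloxy)-3,5-dimethoxyphenoxy]-3-(trimethylsilyloxy)but-2-enoate F2. γ-Deprotonation and a second silylation (LiN(i-Pr)2, Me3SiCl, −78 °C) would give 4-[4-(benzyloxy)-3,5-dimethoxyphenoxy]-1-methoxy-1,3-bis(trimethylsilyloxy)buta-1,3-diene F3. Mukaiyama-type γ-acylation of this diene with methyl 3-chloro-3-oxopropanoate (CH2Cl2, −78 °C to rt, aqueous work-up) would deliver diester 9, where the route is rejoined.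

Step 5 (Dieckmann closure of ring A). O-acylation to a 4-hydroxy-2-pyranone and methoxide-induced retro-Claisen cleavage at the aryloxy-bearing carbon may outrun C-acylation. In that case ring A would be brought in as a preformed arene, which gives up the ring construction; the fallback sets out from bromoaldehyde 16 and returns at AB phenol 15. Commercial 2,4,6-trimethoxyphenol would be coupled with 16 under the Ullmann conditions of step 9 to 2,6-dimethoxy-4-(2,4,6-trimethoxyphenoxy)benzaldehyde F4. Baeyer–Villiger oxidation (mCPBA) would give 2,6-dimethoxy-4-(2,4,6-trimethoxyphenoxy)phenyl formate F5, and methanolysis of this formate would give 15, which re-enters the route at step 9; steps 1 to 8 would then not be needed.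

Step 12 (ether between rings C and D, the only one with three ortho substituents around the oxygen). Steric crowding at both partners may slow the copper-mediated C–O bond formation so much that protodebromination of 22 and oxidative degradation of the electron-rich phenol take over. The fallback forms this congested ether first, on small fragments, by nucleophilic aromatic substitution; it sets out from AB phenol 15 and returns at ABCD aldehyde 23, replacing steps 9, 10 and 12. Commercial 5-fluoro-1,2,3-trimethoxybenzene would be formylated as in step 11, through 2-[chloro(methoxy)methyl]-1-fluoro-3,4,5-trimethoxybenzene F6, to 6-fluoro-2,3,4-trimethoxybenzaldehyde F7. The fluoride, activated by the ortho-formyl group, would be displaced by commercial 4-bromo-2,6-dimethoxyphenol (Cs2CO3, DMSO, 120 °C; the aryl bromide is inert without copper) to give 6-(4-bromo-2,6-dimethoxyphenoxy)-2,3,4-trimethoxybenzaldehyde F8. The unhindered bromide of this aldehyde would then be coupled with 15 under the conditions of step 9 to give 23 directly.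

**Further compounds**

F1 | step 4 | methyl 4-[4-(benzyloxy)-3,5-dimethoxyphenoxy]-3-oxobutanoate | COC(=O)CC(=O)COc1cc(OC)c(OCc2ccccc2)c(OC)c1
F2 | step 4 | methyl 4-[4-(benzyloxy)-3,5-dimethoxyphenoxy]-3-(trimethylsilyloxy)but-2-enoate (double-bond isomers not separated) | COC(=O)C=C(COc1cc(OC)c(OCc2ccccc2)c(OC)c1)O[Si](C)(C)C
F3 | step 4 | 4-[4-(benzyloxy)-3,5-dimethoxyphenoxy]-1-methoxy-1,3-bis(trimethylsilyloxy)buta-1,3-diene (mixture of double-bond isomers) | COC(O[Si](C)(C)C)=CC(O[Si](C)(C)C)=COc1cc(OC)c(OCc2ccccc2)c(OC)c1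
F4 | step 5 | 2,6-dimethoxy-4-(2,4,6-trimethoxyphenoxy)benzaldehyde | COc1cc(OC)c(Oc2cc(OC)c(C=O)c(OC)c2)c(OC)c1
F5 | step 5 | 2,6-dimethoxy-4-(2,4,6-trimethoxyphenoxy)phenyl formate | COc1cc(OC)c(Oc2cc(OC)c(OC=O)c(OC)c2)c(OC)c1
F6 | step 12 | 2-[chloro(methoxy)methyl]-1-fluoro-3,4,5-trimethoxybenzene (racemic) | COC(Cl)c1c(F)cc(OC)c(OC)c1OC
F7 | step 12 | 6-fluoro-2,3,4-trimethoxybenzaldehyde | COc1cc(F)c(C=O)c(OC)c1OC
F8 | step 12 | 6-(4-bromo-2,6-dimethoxyphenoxy)-2,3,4-trimethoxybenzaldehyde | COc1cc(Oc2c(OC)cc(Br)cc2OC)c(C=O)c(OC)c1OC
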